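**Assumptions (one line each)**
- The target SMILES corresponds to aminal CH = S and quaternary aminal carbon = R; the route is built to that.
- N-(2,2,2-trichloroethoxysulfonyl)urea (5) is taken as a catalogue reagent; if unavailable it is one step from commercial 2,2,2-trichloroethyl sulfamate (Cl3CC(O)NCO, then K2CO3/MeOH).

## Retrosynthetic overview
1. Target ⇐ phakellstatin (8) by late-stage C4/C5 dibromination of the pyrrole, so the bromines never see Zn or the Rh nitrenoid.
2. Imidazolidinone ring (formed last) ⇐ stereoretentive Rh-nitrenoid C–H amination: a urea nitrene inserts into the α-C–H of a D-proline-derived centre, making the quaternary aminal directly (no enamide, no oxidative urea addition to an alkene).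
3. Urea–C(aminal) bond ⇐ Mitsunobu inversion of the tricyclic carbinolamine 4 with TcesNHC(O)NH2.
4. Pyrazinone ring ⇐ oxidation and hemiaminal closure of N-(pyrrol-2-ylcarbonyl)-D-prolinol, from D-prolinol + 2-(trichloroacetyl)pyrrole.
5. Ring order: pyrrole and pyrrolidine purchased → pyrazinone (step 2) → imidazolidinone (step 4).

## Route

**Step 1**
Reactants: 1, D-prolinol [(R)-pyrrolidin-2-ylmethanol]; 2, 2-(trichloroacetyl)pyrrole
Product: 3, (R)-[2-(hydroxymethyl)pyrrolidin-1-yl](1H-pyrrol-2-yl)methanone
Conditions: Et3N, MeCN, rt
Reagents that add atoms: none (all atoms come from 1 and 2; CHCl3 is lost)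
Why: Haloform-type N-acylation, in which the secondary amine attacks the activated trichloromethyl ketone chemoselectively over the primary OH and CCl3⁻ leaves; the stereocentre is untouched.

**Step 2**
Reactants: 3
Product: 4, (10S,10aR)-10-hydroxy-2,3,10,10a-tetrahydro-1H,5H-dipyrrolo[1,2-a:1',2'-d]pyrazin-5-one (tricyclic carbinolamine, OH trans to H-10a)
Conditions: IBX (1.2 equiv), DMSO, rt
Reagents that add atoms: none
Why: IBX oxidation gives the N-acyl-D-prolinal, which closes reversibly onto the pyrrole N–H (hemiaminal formation) and is expected to settle as the epimer with pseudo-axial OH trans to the pseudo-axial H-10a (anomeric-type overlap with the pyrrole N, no peri strain), while the neutral rt conditions leave C-10a unepimerised.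

**Step 3**
Reactants: 4; 5, N-(2,2,2-trichloroethoxysulfonyl)urea (TcesNHC(O)NH2)
Product: 6, 2,2,2-trichloroethyl N-carbamoyl-N-[(10R,10aR)-5-oxo-2,3,10,10a-tetrahydro-1H,5H-dipyrrolo[1,2-a:1',2'-d]pyrazin-10-yl]sulfamate (urea N cis to H-10a)
Conditions: PPh3, DIAD, THF, 0 °C → rt
Reagents that add atoms: none (all new atoms come from 5)
Why: Mitsunobu N-alkylation, in which the acidic sulfonyl N–H of 5 (pKa ≈ 5) is the pronucleophile and displaces the oxyphosphonium by SN2 with inversion at C-10 (SN1 is disfavoured because the acylpyrrole nitrogen is a poor cation donor), placing the nitrogen cis to H-10a and leaving a primary C(O)NH2 as the nitrene precursor.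

**Step 4 (key step)**
Reactants: 6
Product: 7, N-Tces-phakellstatin (tetracycle; Tces on the urea nitrogen attached to the aminal CH; aminal C = R because of the Tces priority change, quaternary C = R)
Conditions: Rh2(esp)2 (3 mol %), PhI(OAc)2, MgO, toluene, 40 °C
Reagents that add atoms: none
Why: Du Bois-type Rh(II)-nitrenoid intramolecular C–H amination of an N-sulfonyl urea, in which the carbamoyl nitrene inserts in a concerted, stereoretentive way into the adjacent tertiary α-amido C–H (5-membered ring, gauche N/H geometry), so the D-prolinol stereocentre becomes the quaternary aminal with retention and the cis ring fusion fixes the aminal CH relative to it.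

**Step 5**
Reactants: 7
Product: 8, phakellstatin (aminal CH = S, quaternary C = R)
Conditions: Zn dust, AcOH/MeOH, rt; then HCl/MeOH, 40 °C
Reagents that add atoms: none
Why: Reductive fragmentation of the trichloroethyl sulfamate (Zn insertion and β-elimination) gives the N-sulfonate, which is solvolysed in acidic methanol; the cyclic urea, aminals and acylpyrrole are inert, so no stereocentre is touched.

**Step 6**
Reactants: 8
Product: 9, dibromophakellstatin (target)
Conditions: NBS (2.1 equiv), THF, 0 °C → rt, dark
Reagents that add atoms: N-bromosuccinimide, O=C1CCC(=O)N1Br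
Why: Electrophilic aromatic bromination of the N-alkyl-2-acylpyrrole occurs at C-4 and C-5 (C-3 is deactivated by the adjacent carbonyl), urea N–Br formation is reversible, and no stereocentre is involved.

## Compound list
1 | D-prolinol, (R)-pyrrolidin-2-ylmethanol | OC[C@H]1CCCN1 | starting material
2 | 2-(trichloroacetyl)pyrrole | O=C(c1ccc[nH]1)C(Cl)(Cl)Cl | starting material
3 | (R)-[2-(hydroxymethyl)pyrrolidin-1-yl](1H-pyrrol-2-yl)methanone | OC[C@H]1CCCN1C(=O)c1ccc[nH]1 | intermediate
4 | (10S,10aR)-10-hydroxy-2,3,10,10a-tetrahydro-1H,5H-dipyrrolo[1,2-a:1',2'-d]pyrazin-5-one | O[C@@H]1n2cccc2C(=O)N2CCC[C@H]12 | intermediate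
5 | N-(2,2,2-trichloroethoxysulfonyl)urea | NC(=O)NS(=O)(=O)OCC(Cl)(Cl)Cl | starting material
6 | 2,2,2-trichloroethyl N-carbamoyl-N-[(10R,10aR)-5-oxo-2,3,10,10a-tetrahydro-1H,5H-dipyrrolo[1,2-a:1',2'-d]pyrazin-10-yl]sulfamate | NC(=O)N([C@H]1n2cccc2C(=O)N2CCC[C@H]12)S(=O)(=O)OCC(Cl)(Cl)Cl | intermediate
7 | N-Tces-phakellstatin (Tces on the aminal-side urea N) | O=C1N(S(=O)(=O)OCC(Cl)(Cl)Cl)[C@H]2n3cccc3C(=O)N3CCC[C@]23N1 | intermediate
8 | phakellstatin | O=C1N[C@H]2n3cccc3C(=O)N3CCC[C@]23N1 | intermediate
9 | dibromophakellstatin | O=C1N[C@H]2n3c(cc(Br)c3Br)C(=O)N3CCC[C@]23N1 | target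

## Summary
Total steps: 6. Longest linear sequence: 6 (from D-prolinol).

**Three steps most likely to fail, with fallbacks**

1. **Step 4 (C–H amination).** The α-amido C–H is inductively deactivated by the neighbouring aminal, the unbrominated pyrrole may be attacked by the nitrenoid, and the N-sulfonylurea may eliminate to the achiral enamide. Fallback: build the quaternary C–N bond by a stereoretentive Curtius rearrangement instead. Starting from L-proline, use Seebach self-regeneration of stereocentres (pivalaldehyde N,O-acetal, LDA, BOMCl) to install the CH2OBn arm, then acylate with 2. Curtius rearrangement (DPPA, then NH3) gives the urea on the quaternary carbon, and debenzylation, oxidation and acid-mediated double N-cyclisation onto the aldehyde give 8. L-proline is the correct antipode there because the carbon arm replaces H and nitrogen replaces CO2H.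

2. **Step 3 (Mitsunobu on the hemiaminal).** E2 loss to the enamide, SN1 leakage to the trans epimer (which cannot cyclise) and O-alkylation of the bulky sulfonylurea are all possible. Fallback: install nitrogen as azide (DPPA, PPh3/DIAD; a small, non-basic nucleophile) with inversion. Then build the nitrene precursor stepwise: Staudinger reduction, N-sulfamoylation with Cl3CCH2OSO2Cl, and carbamoylation (Cl3CC(O)NCO, then K2CO3/MeOH) to reach 6.

3. **Step 2 (hemiaminal formation).** Over-oxidation to the imide, enolisation of the transient α-amino aldehyde, or formation of the OH-cis epimer would undermine step 3. Fallback: form the pyrazinone ring by lactamisation instead. D-proline methyl ester + 2, then NaH, gives the cyclic N-acylpyrrole imide, and NaBH4 reduces the acylpyrrole C=O to 4 without a free aldehyde. If the OH-cis epimer results, go through the C-10 chloride (inversion) and displace with the potassium salt of 5 (second inversion) to reach 6 with net retention.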